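**Assumptions:** The target is (2S,4R), which is the 2,4-trans isomer (Ph and OH on opposite faces). I assume (R)-t-Bu-PyOx delivers the (2S) arylation product; the (S)-ligand would be used otherwise.

**Retrosynthesis**
- The target is the 2,4-trans flavan-4-ol. Disconnecting C4–OH gives (2S)-5,7-dimethoxy-8-prenylflavanone, reached by a bulky-hydride reduction that puts the OH axial (trans to Ph).
- The flavanone C2–Ph bond is made last in the ring construction: an enantioselective Pd-catalysed conjugate arylation of the achiral 5,7-dimethoxy-8-prenylchromone with PhB(OH)2. This replaces the usual chalcone/oxa-Michael closure.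
- The chromone pyranone ring (O1–C2) is closed from the 2'-hydroxyacetophenone via its DMF-DMA enaminone.
- The prenyl group is installed first, on a resorcinol-type acetophenone at the position flanked by two oxygens.

**Route**

Step 1
Reactants: 1 (2',4'-dihydroxy-6'-methoxyacetophenone), 2 (prenyl bromide)
Product: 3 (1-[2,4-dihydroxy-6-methoxy-3-(3-methylbut-2-enyl)phenyl]ethanone)
Conditions: KOH, H2O/MeOH, 0 °C → rt
Reagents that add atoms: prenyl bromide, CC(C)=CCBr
Why: Ortho C-alkylation of the resorcinol-type phenoxide occurs at C3', the carbon flanked by two oxygens and therefore the most nucleophilic; no stereocentre is involved.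

Step 2
Reactants: 3, 4 (iodomethane)
Product: 5 (2'-hydroxy-4',6'-dimethoxy-3'-prenylacetophenone)
Conditions: MeI, K2CO3, acetone, reflux
Reagents that add atoms: iodomethane, CI
Why: Selective Williamson O-methylation of the free 4'-OH; the 2'-OH is locked in a hydrogen bond to the ketone and stays unmethylated, and the prenyl alkene is inert.

Step 3
Reactants: 5, 6 (DMF-DMA)
Product: 7 ((E)-3-(dimethylamino)-1-(2-hydroxy-4,6-dimethoxy-3-prenylphenyl)prop-2-en-1-one)
Conditions: DMF-DMA (3 equiv), neat, 100 °C, 12 h
Reagents that add atoms: N,N-dimethylformamide dimethyl acetal, CN(C)C(OC)OC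
Why: Condensation of the acetyl methyl with DMF-DMA gives the enaminone; the E geometry is set by conjugation.

Step 4
Reactants: 7
Product: 8 (5,7-dimethoxy-8-prenyl-4H-chromen-4-one)
Conditions: 2 M HCl, THF, 0 °C → rt, 2 h
Reagents that add atoms: none
Why: Acid-promoted intramolecular conjugate addition of the phenol to the enaminone, then loss of Me2NH, closes the pyranone ring (chromone synthesis via enaminone); the product is achiral and the cold, short acid exposure limits prenyl hydroarylation.

Step 5
Reactants: 8, 9 (phenylboronic acid)
Product: 10 ((2S)-5,7-dimethoxy-8-prenylflavanone)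
Conditions: Pd(OCOCF3)2 (10 mol%), (R)-t-Bu-PyOx (12 mol%), PhB(OH)2 (3 equiv), NH4PF6, H2O (5 equiv), ClCH2CH2Cl, 60 °C
Reagents that add atoms: phenylboronic acid, OB(O)c1ccccc1
Why: Enantioselective Pd-catalysed 1,4-arylation (Stoltz-type conjugate addition); the chiral Pd–aryl adds to the chromone C2=C3 bond, Ph going to C2 with face selectivity set by the ligand, and protonolysis of the Pd-enolate gives the flavanone.
Proposed new method: Cationic Pd(II)/PyOx arylation of this electron-rich, vinylogous-ester chromone (5,7-dimethoxy, 8-prenyl) is not precedented; the mechanism is transmetalation to ArPd+, coordination and syn-carbopalladation of C2=C3, then protonolysis of the Pd-enolate, and the closest known reaction is Pd/PyOx conjugate arylation of cyclic enones and simple chromones.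

Step 6
Reactants: 10, 11 (L-Selectride)
Product: 12 (target, (2S,4R)-5,7-dimethoxy-8-prenylflavan-4-ol)
Conditions: L-Selectride (1.5 equiv), THF, −78 °C; then NaOH/H2O2 workup, no acid
Reagents that add atoms: none (hydride and proton only)
Why: Hydride reduction of the ketone; the bulky borohydride attacks equatorially on the half-chair with the 2-Ph pseudo-equatorial, giving the axial 4-OH trans to Ph, i.e. (4R), while C2 is untouched at −78 °C.

**Compound list**

| No. | Name | SMILES | Role |
|---|---|---|---|
| 1 | 2',4'-Dihydroxy-6'-methoxyacetophenone | COc1cc(O)cc(O)c1C(C)=O | starting material |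
| 2 | Prenyl bromide | CC(C)=CCBr | starting material (reagent) |
| 3 | 2',4'-Dihydroxy-6'-methoxy-3'-prenylacetophenone | COc1cc(O)c(CC=C(C)C)c(O)c1C(C)=O | intermediate |
| 4 | Iodomethane | CI | starting material (reagent) |
| 5 | 2'-Hydroxy-4',6'-dimethoxy-3'-prenylacetophenone | COc1cc(OC)c(CC=C(C)C)c(O)c1C(C)=O | intermediate |
| 6 | DMF-DMA | CN(C)C(OC)OC | starting material (reagent) |
| 7 | Enaminone | COc1cc(OC)c(CC=C(C)C)c(O)c1C(=O)/C=C/N(C)C | intermediate |
| 8 | 5,7-Dimethoxy-8-prenylchromone | COc1cc(OC)c2c(c1CC=C(C)C)OC=CC2=O | intermediate |
| 9 | Phenylboronic acid | OB(O)c1ccccc1 | starting material (reagent) |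
| 10 | (2S)-5,7-Dimethoxy-8-prenylflavanone | COc1cc(OC)c2c(c1CC=C(C)C)O[C@H](c1ccccc1)CC2=O | intermediate |
| 11 | L-Selectride | CCC(C)[BH-](C(C)CC)C(C)CC.[Li+] | starting material (reagent) |
| 12 | (2S,4R)-5,7-Dimethoxy-8-prenylflavan-4-ol (CID442542) | COc1cc(OC)c2c(c1CC=C(C)C)O[C@H](c1ccccc1)C[C@H]2O | target |

**Totals:** 6 steps, longest linear sequence 6 (1 → 3 → 5 → 7 → 8 → 10 → 12).

**Three steps most likely to fail**
1. **Step 5 (Pd-catalysed arylation).** The deactivated chromone may react slowly or give low ee. Fallback: build the 2'-hydroxy-4',6'-dimethoxy-3'-prenylchalcone from 5 and PhCHO, then close the ring with an enantioselective bifunctional-catalyst oxa-Michael cyclisation to give 10.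
2. **Step 6 (trans selectivity).** The dr may be modest, or C2 may epimerise by retro-oxa-Michael. Fallback: reduce 10 with NaBH4 or Ru-TsDPEN to the cis-alcohol, then invert C4 by Mitsunobu with p-nitrobenzoic acid and hydrolyse, accepting the risk of SN1 ionisation at this electron-rich benzylic position.
3. **Step 1 (regioselective C-prenylation).** C- versus O-alkylation, over-prenylation, or C5' attack could give a poor yield. Fallback: MOM-protect 3,5-dimethoxyphenol, ortho-lithiate and prenylate with CuI/prenyl bromide, then remove the MOM group and install the acetyl group by BF3/AcOH ortho-acylation to reach 5.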